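**Strategy.** The route rests on cutting the oxolane C4–O bond (cembrane numbering: C1 carries acrylate carbon C15, C12 the lactone oxygen, C11 the ketone). The 2,5-cis oxolane (O, C4–C7) flanked by the C3 and C8 carbinols, each anti to its ring C–O bond, is the imprint of a (3E,7E)-diene bis-epoxide. In one operation, aqueous acid lets the C11 ketone open the 7,8-epoxide at C8, and the freed C7 oxygen closes the oxolane on C4 of the 3,4-epoxide, fixing C3, C4, C7 and C8. The precursor is the 14-membered diepoxy keto lactone, built from a Baeyer–Villiger-derived ε-lactone and a geranyl-type iodide by Negishi coupling and π-allyl macrocyclisation.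

Key step: step 21

Remark: cembrane numbering is used throughout (C16 = lactone carbonyl, C17 = exocyclic methylene, C13 and C14 = lactone-ring CH2 groups). The target is taken in the open keto form drawn; its C8-hydroxyl/C11-ketone hemiketal is a tautomer.

**Lactone branch**

Step 1
Reactants: 1 cyclohex-2-en-1-one
Product: 2 (3S)-3-ethenylcyclohexan-1-one
Conditions: CH2=CHBF3K, [Rh(cod)2]BF4 (3 mol%), (S)-2,2′-bis(diphenylphosphino)-1,1′-binaphthyl, toluene–H2O, 100 °C
Reagents that add atoms: potassium vinyltrifluoroborate, C=C[B-](F)(F)F.[K+]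
Why: Rhodium-catalysed asymmetric conjugate addition (Hayashi–Miyaura reaction) transfers the vinyl group to one enantioface of the enone under control of the (S)-configured bisphosphine, which should set the future C1 as 3S.

Step 2
Reactants: 2 (3S)-3-ethenylcyclohexan-1-one
Product: 3 benzyl (4S)-4-ethenyl-2-oxocyclohexane-1-carboxylate (C1 epimers and enol)
Conditions: NaH, (BnO)2CO, THF, reflux; aq. NH4Cl
Reagents that add atoms: dibenzyl carbonate, O=C(OCc1ccccc1)OCc1ccccc1
Why: Claisen-type C-acylation of the ketone enolate under equilibrating conditions should occur at the α-carbon remote from the vinyl-bearing carbon, giving an enolisable β-keto ester whose C1 centre is not yet fixed.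

Step 3
Reactants: 3 benzyl (4S)-4-ethenyl-2-oxocyclohexane-1-carboxylate
Product: 4 benzyl (1S,4S)-4-ethenyl-1-methyl-2-oxocyclohexane-1-carboxylate
Conditions: MeI, K2CO3, acetone, rt
Reagents that add atoms: iodomethane, CI
Why: C-alkylation of the β-keto ester enolate, in which axial attack of iodomethane on the half-chair with the vinyl group equatorial should place methyl cis to vinyl and so set the quaternary centre (future C12) relative to C1; the minor epimer is removed by chromatography.

Step 4
Reactants: 4 benzyl (1S,4S)-4-ethenyl-1-methyl-2-oxocyclohexane-1-carboxylate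
Product: 6 benzyl (1S,4S)-4-(hydroxymethyl)-1-methyl-2-oxocyclohexane-1-carboxylate, via aldehyde 5 (not isolated)
Conditions: O3, CH2Cl2–MeOH, −78 °C; Me2S; then NaBH(OAc)3, AcOH, 0 °C
Reagents that add atoms: ozone, [O-][O+]=O
Why: Ozonolysis with reductive work-up cleaves the vinyl group to the aldehyde, which NaBH(OAc)3 should reduce chemoselectively beside the hindered ketone, the cold, non-basic sequence keeping the α-stereocentre intact.

Step 5
Reactants: 6 benzyl (1S,4S)-4-(hydroxymethyl)-1-methyl-2-oxocyclohexane-1-carboxylate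
Product: 7 benzyl (1S,4S)-4-(bromomethyl)-1-methyl-2-oxocyclohexane-1-carboxylate
Conditions: CBr4, PPh3, CH2Cl2, 0 °C
Reagents that add atoms: tetrabromomethane, BrC(Br)(Br)Br
Why: Appel reaction of the primary alcohol, carried out now because a free γ-hydroxyl would translactonise to a butyrolactone once the ε-lactone exists.

Step 6
Reactants: 7 benzyl (1S,4S)-4-(bromomethyl)-1-methyl-2-oxocyclohexane-1-carboxylate
Product: 8 benzyl (2R,5S)-5-(bromomethyl)-2-methyl-7-oxooxepane-2-carboxylate
Conditions: mCPBA, NaHCO3, CH2Cl2, 0 °C → rt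
Reagents that add atoms: 3-chloroperoxybenzoic acid, OOC(=O)c1cccc(Cl)c1
Why: Baeyer–Villiger oxidation, in which the fully substituted α-carbon should migrate in preference to the CH2 group with retention of configuration, placing the ring oxygen on the future C12 and giving the ε-lactone.

**Diene branch**

Step 7
Reactants: 9 6-methylhept-5-en-2-one
Product: 11 6-methylhept-5-en-1-yne, via enol phosphate 10 (not isolated)
Conditions: LiN(iPr)2, THF, −78 °C; ClP(O)(OEt)2; then LiN(iPr)2 (2.3 equiv), −78 °C → rt
Reagents that add atoms: none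
Why: Kinetic enolisation on the methyl side, O-phosphorylation and base-induced elimination of the enol phosphate (methyl ketone to terminal alkyne conversion) should give the enyne.

Step 8
Reactants: 11 6-methylhept-5-en-1-yne
Product: 12 (2E)-2-methylhept-2-en-6-yn-1-ol
Conditions: SeO2 (0.5 equiv), tBuOOH, CH2Cl2, rt
Reagents that add atoms: tert-butyl hydroperoxide, CC(C)(C)OO
Why: Selenium dioxide allylic oxidation (ene reaction then [2,3]-sigmatropic shift) is selective for the methyl group trans to the chain on the trisubstituted olefin and should give the E-allylic alcohol.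

Step 9
Reactants: 12 (2E)-2-methylhept-2-en-6-yn-1-ol
Product: 13 tert-butyldimethyl{[(2E)-2-methylhept-2-en-6-yn-1-yl]oxy}silane
Conditions: TBSCl, imidazole, DMF, rt
Reagents that add atoms: tert-butyl(chloro)dimethylsilane, CC(C)(C)[Si](C)(C)Cl
Why: Silylation gives an ether inert to organoaluminium and organozinc reagents and to amide bases.

Step 10
Reactants: 13 tert-butyldimethyl{[(2E)-2-methylhept-2-en-6-yn-1-yl]oxy}silane
Product: 15 tert-butyl{[(2E,6E)-7-iodo-2,6-dimethylhepta-2,6-dien-1-yl]oxy}dimethylsilane, via alkenylalane 14 (not isolated)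
Conditions: Me3Al, Cp2ZrCl2 (0.25 equiv), CH2Cl2, 0 °C → rt; then I2, THF, −30 °C
Reagents that add atoms: trimethylaluminium, C[Al](C)C; iodine, II
Why: Zirconium-catalysed carboalumination (Negishi carboalumination) adds methyl and aluminium syn across the terminal alkyne with methyl on the internal carbon, and iodinolysis with retention should give the E vinyl iodide that becomes C3=C4.

**Union, ring closure and endgame**

Step 11
Reactants: 8 benzyl (2R,5S)-5-(bromomethyl)-2-methyl-7-oxooxepane-2-carboxylate; 15 tert-butyl{[(2E,6E)-7-iodo-2,6-dimethylhepta-2,6-dien-1-yl]oxy}dimethylsilane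
Product: 17 benzyl (2R,5R)-5-[(2E,6E)-8-(tert-butyldimethylsilyloxy)-3,7-dimethylocta-2,6-dien-1-yl]-2-methyl-7-oxooxepane-2-carboxylate, via alkylzinc bromide 16 (not isolated)
Conditions: Zn dust, LiCl, THF, 50 °C; then 15, Pd(OAc)2 (3 mol%), 2-dicyclohexylphosphino-2′,6′-dimethoxybiphenyl, THF, rt
Reagents that add atoms: none
Why: Zinc insertion into the primary C–Br bond tolerates lactone and ester, and the Negishi sp3–sp2 coupling should join C2 to C3 with retention of the E geometry.

Step 12
Reactants: 17 (Negishi product)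
Product: 18 benzyl (2R,5R)-6-[(dimethylamino)methyl]-5-[(2E,6E)-8-(tert-butyldimethylsilyloxy)-3,7-dimethylocta-2,6-dien-1-yl]-2-methyl-7-oxooxepane-2-carboxylate (C6 epimers)
Conditions: LiN(iPr)2, THF, −78 °C; CH2=NMe2+ I−, −78 → 0 °C
Reagents that add atoms: N,N-dimethylmethyleneiminium iodide, C=[N+](C)C.[I-]
Why: The lactone α-CH2 is the only enolisable position, and aminomethylation of its lithium enolate (Mannich reaction) installs C17 as a base-stable precursor of the α-methylene group, the new C15 centre being erased later.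

Step 13
Reactants: 18 (Mannich base benzyl ester)
Product: 19 (2R,5R)-6-[(dimethylamino)methyl]-5-[(2E,6E)-8-(tert-butyldimethylsilyloxy)-3,7-dimethylocta-2,6-dien-1-yl]-2-methyl-7-oxooxepane-2-carboxylic acid
Conditions: Pd(OAc)2 (5 mol%), Et3SiH, Et3N, CH2Cl2, rt; then MeOH–H2O
Reagents that add atoms: none
Why: Palladium-catalysed silane hydrogenolysis of the benzyl ester (transfer hydrogenolysis via the silyl ester) should leave the trisubstituted olefins, the silyl ether and the lactone untouched.

Step 14
Reactants: 19 (carboxylic acid)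
Product: 21 tert-butyl 3-{(2R,5R)-6-[(dimethylamino)methyl]-5-[(2E,6E)-8-(tert-butyldimethylsilyloxy)-3,7-dimethylocta-2,6-dien-1-yl]-2-methyl-7-oxooxepan-2-yl}-3-oxopropanoate, via acyl imidazole 20 (not isolated)
Conditions: CDI, THF, rt; then HO2CCH2CO2tBu, MgCl2, Et3N, THF, 40 °C
Reagents that add atoms: mono-tert-butyl malonate, OC(=O)CC(=O)OC(C)(C)C
Why: Masamune–Brooks homologation, in which the acyl imidazole C-acylates the magnesium enolate of the malonate half-ester with loss of CO2, should give the β-keto ester that brings in C10.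

Step 15
Reactants: 21 (β-keto ester silyl ether)
Product: 22 tert-butyl 3-{(2R,5R)-6-[(dimethylamino)methyl]-5-[(2E,6E)-8-hydroxy-3,7-dimethylocta-2,6-dien-1-yl]-2-methyl-7-oxooxepan-2-yl}-3-oxopropanoate
Conditions: Bu4NF, AcOH, THF, 0 °C → rt
Reagents that add atoms: none
Why: Fluoride-induced cleavage of the silyl ether, buffered with acetic acid so that the β-keto ester and the Mannich base are not disturbed.

Step 16
Reactants: 22 (allylic alcohol)
Product: 23 tert-butyl 3-{(2R,5R)-6-[(dimethylamino)methyl]-5-[(2E,6E)-8-(methoxycarbonyloxy)-3,7-dimethylocta-2,6-dien-1-yl]-2-methyl-7-oxooxepan-2-yl}-3-oxopropanoate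
Conditions: ClCO2Me, pyridine, CH2Cl2, 0 °C
Reagents that add atoms: methyl chloroformate, COC(=O)Cl
Why: Acylation of the primary allylic alcohol gives the carbonate that ionises under neutral conditions in the ring closure.

Step 17
Reactants: 23 (allylic carbonate)
Product: 24 (1R,3E,7E,12R)-10-(tert-butoxycarbonyl)-17-(dimethylamino)-11-oxocembra-3,7-dien-16,12-olide (C10 and C15 epimers)
Conditions: Pd2(dba)3·CHCl3 (5 mol%), 1,2-bis(diphenylphosphino)ethane, THF, 65 °C, slow addition (final 1 mM)
Reagents that add atoms: none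
Why: Tsuji–Trost allylic alkylation, in which zerovalent palladium ionises the carbonate and the β-keto ester carbon C10, deprotonated by the released methoxide, should attack the unsubstituted terminus C9 of the π-allyl complex to close the 14-membered ring with the E olefin retained, high dilution disfavouring oligomers.

Step 18
Reactants: 24 (macrocyclic β-keto ester)
Product: 27 (1R,3E,7E,12R)-17-(dimethylamino)-11-oxocembra-3,7-dien-16,12-olide (C15 epimers), via trimethylsilyl ester 25 (not isolated), via β-keto acid 26 (not isolated)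
Conditions: Me3SiOSO2CF3, 2,6-lutidine, CH2Cl2, 0 °C; then THF–H2O, 45 °C
Reagents that add atoms: none
Why: The silyl triflate converts the tert-butyl ester into a silyl ester without protic acid, and hydrolysis then decarboxylation of the β-keto acid should leave the C11 ketone with both olefins intact.

Step 19
Reactants: 27 (macrocyclic amino ketone)
Product: 29 (1R,3E,7E,12R)-11-oxocembra-3,7,15(17)-trien-16,12-olide, via ammonium iodide 28 (not isolated)
Conditions: MeI, THF–MeOH, rt; evaporate; NaHCO3, H2O–EtOAc, rt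
Reagents that add atoms: none
Why: Quaternisation of the Mannich base and E1cB (Hofmann-type) elimination should unveil the α-methylene lactone without enolate chemistry at the ketone.

Step 20
Reactants: 29 (macrocyclic triene)
Product: 30 (1R,3S,4S,7S,8S,12R)-3,4:7,8-diepoxy-11-oxocembr-15(17)-en-16,12-olide
Conditions: 1,2:4,5-di-O-isopropylidene-β-L-erythro-2,3-hexodiulo-2,6-pyranose (0.6 equiv), KHSO5 (as 2KHSO5·KHSO4·K2SO4), K2CO3, Bu4NHSO4, MeCN–CH2(OMe)2–aq. Na2B4O7, 0 °C
Reagents that add atoms: potassium peroxymonosulfate, [K+].[O-]S(=O)(=O)OO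
Why: Shi asymmetric epoxidation, in which the chiral dioxirane from the L-fructose-derived ketone should epoxidise each E-trisubstituted olefin through a spiro transition state to the S,S-epoxide (setting C3, C4, C7 and C8), the olefin planes of the 14-membered ring being able to present either face and the electron-poor acrylate being inert.

Step 21
Reactants: 30 (bis-epoxide)
Product: 32 (1R,3S,4R,7S,8R,12R)-4,7-epoxy-3,8-dihydroxy-11-oxocembr-15(17)-en-16,12-olide (target), via epoxy diol 31 (not isolated)
Conditions: (±)-camphor-10-sulfonic acid (0.2 equiv), THF–H2O (5:1), 0 °C → rt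
Reagents that add atoms: water, O
Why: Protonation of the 7,8-epoxide lets the C11 carbonyl oxygen open it at tertiary C8 with inversion; hydration of the cyclic oxocarbenium ion returns the ketone and leaves the 7,8-diol 31, whose C7 hydroxyl then attacks C4 of the protonated 3,4-epoxide with inversion, forming the oxolane O–C4 bond and freeing the C3 hydroxyl. The closest known reaction type is the acid-catalysed hydroxy-epoxide and diepoxide cascade that converts 1,5-diene bis-epoxides into 2,5-disubstituted oxolane diols. The oxolane closes in the 5-exo-tet mode at the tertiary epoxide carbon, faster than 6-endo attack at C3 or 6-exo closure by the C8 hydroxyl. C3 and C7 keep, and C4 and C8 invert, the configurations written into the two trans-epoxides by the epoxidation catalyst, so all four centres and the 2,5-cis oxolane follow stereospecifically. The selectivity needed is the direction of the cascade (oxygen delivered to C8 first, the C7 oxygen to C4 second); it is secured by the ketone three carbons from C8, which reaches C8 through a five-membered transition state, and by the tertiary nature of C8 and C4. Excess water, catalytic acid and low temperature reopen any bicyclic ketal formed between the C7 and C8 oxygens and C11 and avoid translactonisation by the C3 hydroxyl.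

**Compound list**

1 | cyclohex-2-en-1-one | O=C1C=CCCC1 | starting material
2 | (3S)-3-ethenylcyclohexan-1-one | O=C1CCC[C@@H](C1)C=C | intermediate
3 | benzyl (4S)-4-ethenyl-2-oxocyclohexane-1-carboxylate (C1 epimers and enol) | O=C1C(C(=O)OCc2ccccc2)CC[C@@H](C1)C=C | intermediate
4 | benzyl (1S,4S)-4-ethenyl-1-methyl-2-oxocyclohexane-1-carboxylate | O=C1[C@](C(=O)OCc2ccccc2)(C)CC[C@@H](C1)C=C | intermediate
5 | benzyl (1S,4S)-4-formyl-1-methyl-2-oxocyclohexane-1-carboxylate | O=C1[C@](C(=O)OCc2ccccc2)(C)CC[C@@H](C1)C=O | intermediate (not isolated)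
6 | benzyl (1S,4S)-4-(hydroxymethyl)-1-methyl-2-oxocyclohexane-1-carboxylate | O=C1[C@](C(=O)OCc2ccccc2)(C)CC[C@@H](C1)CO | intermediate
7 | benzyl (1S,4S)-4-(bromomethyl)-1-methyl-2-oxocyclohexane-1-carboxylate | O=C1[C@](C(=O)OCc2ccccc2)(C)CC[C@@H](C1)CBr | intermediate
8 | benzyl (2R,5S)-5-(bromomethyl)-2-methyl-7-oxooxepane-2-carboxylate | O=C1O[C@](C(=O)OCc2ccccc2)(C)CC[C@@H](C1)CBr | intermediate
9 | 6-methylhept-5-en-2-one | CC(=O)CCC=C(C)C | starting material
10 | diethyl 6-methylhepta-1,5-dien-2-yl phosphate | C=C(CCC=C(C)C)OP(=O)(OCC)OCC | intermediate (not isolated)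
11 | 6-methylhept-5-en-1-yne | C#CCCC=C(C)C | intermediate
12 | (2E)-2-methylhept-2-en-6-yn-1-ol | C#CCC/C=C(C)/CO | intermediate
13 | tert-butyldimethyl{[(2E)-2-methylhept-2-en-6-yn-1-yl]oxy}silane | C#CCC/C=C(C)/CO[Si](C)(C)C(C)(C)C | intermediate
14 | [(1E,5E)-7-(tert-butyldimethylsilyloxy)-2,6-dimethylhepta-1,5-dien-1-yl]dimethylalane | C[Al](C)/C=C(C)/CC/C=C(C)/CO[Si](C)(C)C(C)(C)C | intermediate (not isolated)
15 | tert-butyl{[(2E,6E)-7-iodo-2,6-dimethylhepta-2,6-dien-1-yl]oxy}dimethylsilane | I/C=C(C)/CC/C=C(C)/CO[Si](C)(C)C(C)(C)C | intermediate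
16 | benzyl (2R,5S)-5-[(bromozincio)methyl]-2-methyl-7-oxooxepane-2-carboxylate | O=C1O[C@](C(=O)OCc2ccccc2)(C)CC[C@@H](C1)C[Zn]Br | intermediate (not isolated)
17 | benzyl (2R,5R)-5-[(2E,6E)-8-(tert-butyldimethylsilyloxy)-3,7-dimethylocta-2,6-dien-1-yl]-2-methyl-7-oxooxepane-2-carboxylate | O=C1O[C@](C(=O)OCc2ccccc2)(C)CC[C@@H](C1)C/C=C(C)/CC/C=C(C)/CO[Si](C)(C)C(C)(C)C | intermediate
18 | benzyl (2R,5R)-6-[(dimethylamino)methyl]-5-[(2E,6E)-8-(tert-butyldimethylsilyloxy)-3,7-dimethylocta-2,6-dien-1-yl]-2-methyl-7-oxooxepane-2-carboxylate (C6 epimers) | O=C1O[C@](C(=O)OCc2ccccc2)(C)CC[C@@H](C1CN(C)C)C/C=C(C)/CC/C=C(C)/CO[Si](C)(C)C(C)(C)C | intermediate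
19 | (2R,5R)-6-[(dimethylamino)methyl]-5-[(2E,6E)-8-(tert-butyldimethylsilyloxy)-3,7-dimethylocta-2,6-dien-1-yl]-2-methyl-7-oxooxepane-2-carboxylic acid | O=C1O[C@](C(=O)O)(C)CC[C@@H](C1CN(C)C)C/C=C(C)/CC/C=C(C)/CO[Si](C)(C)C(C)(C)C | intermediate
20 | 1-acylimidazole of acid 19 (carboxyl OH replaced by imidazol-1-yl) | O=C1O[C@](C(=O)n2ccnc2)(C)CC[C@@H](C1CN(C)C)C/C=C(C)/CC/C=C(C)/CO[Si](C)(C)C(C)(C)C | intermediate (not isolated)
21 | tert-butyl 3-{(2R,5R)-6-[(dimethylamino)methyl]-5-[(2E,6E)-8-(tert-butyldimethylsilyloxy)-3,7-dimethylocta-2,6-dien-1-yl]-2-methyl-7-oxooxepan-2-yl}-3-oxopropanoate | O=C1O[C@](C(=O)CC(=O)OC(C)(C)C)(C)CC[C@@H](C1CN(C)C)C/C=C(C)/CC/C=C(C)/CO[Si](C)(C)C(C)(C)C | intermediate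
22 | tert-butyl 3-{(2R,5R)-6-[(dimethylamino)methyl]-5-[(2E,6E)-8-hydroxy-3,7-dimethylocta-2,6-dien-1-yl]-2-methyl-7-oxooxepan-2-yl}-3-oxopropanoate | O=C1O[C@](C(=O)CC(=O)OC(C)(C)C)(C)CC[C@@H](C1CN(C)C)C/C=C(C)/CC/C=C(C)/CO | intermediate
23 | tert-butyl 3-{(2R,5R)-6-[(dimethylamino)methyl]-5-[(2E,6E)-8-(methoxycarbonyloxy)-3,7-dimethylocta-2,6-dien-1-yl]-2-methyl-7-oxooxepan-2-yl}-3-oxopropanoate | O=C1O[C@](C(=O)CC(=O)OC(C)(C)C)(C)CC[C@@H](C1CN(C)C)C/C=C(C)/CC/C=C(C)/COC(=O)OC | intermediate
24 | (1R,3E,7E,12R)-10-(tert-butoxycarbonyl)-17-(dimethylamino)-11-oxocembra-3,7-dien-16,12-olide (C10 and C15 epimers) | O=C1O[C@]2(C)CC[C@@H](C1CN(C)C)C/C=C(C)/CC/C=C(C)/CC(C(=O)OC(C)(C)C)C2=O | intermediate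
25 | trimethylsilyl ester corresponding to 24 | O=C1O[C@]2(C)CC[C@@H](C1CN(C)C)C/C=C(C)/CC/C=C(C)/CC(C(=O)O[Si](C)(C)C)C2=O | intermediate (not isolated)
26 | (1R,3E,7E,12R)-10-carboxy-17-(dimethylamino)-11-oxocembra-3,7-dien-16,12-olide | O=C1O[C@]2(C)CC[C@@H](C1CN(C)C)C/C=C(C)/CC/C=C(C)/CC(C(=O)O)C2=O | intermediate (not isolated)
27 | (1R,3E,7E,12R)-17-(dimethylamino)-11-oxocembra-3,7-dien-16,12-olide (C15 epimers) | O=C1O[C@]2(C)CC[C@@H](C1CN(C)C)C/C=C(C)/CC/C=C(C)/CCC2=O | intermediate
28 | trimethylammonium iodide of 27 | O=C1O[C@]2(C)CC[C@@H](C1C[N+](C)(C)C)C/C=C(C)/CC/C=C(C)/CCC2=O.[I-] | intermediate (not isolated)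
29 | (1R,3E,7E,12R)-11-oxocembra-3,7,15(17)-trien-16,12-olide | C=C1C(=O)O[C@]2(C)CC[C@@H]1C/C=C(C)/CC/C=C(C)/CCC2=O | intermediate
30 | (1R,3S,4S,7S,8S,12R)-3,4:7,8-diepoxy-11-oxocembr-15(17)-en-16,12-olide | C=C1C(=O)O[C@]2(C)CC[C@@H]1C[C@@H]3O[C@@]3(C)CC[C@@H]4O[C@@]4(C)CCC2=O | intermediate
31 | (1R,3S,4S,7S,8R,12R)-3,4-epoxy-7,8-dihydroxy-11-oxocembr-15(17)-en-16,12-olide | C=C1C(=O)O[C@]2(C)CC[C@@H]1C[C@@H]3O[C@@]3(C)CC[C@H](O)[C@](C)(O)CCC2=O | intermediate (not isolated)
32 | (1R,3S,4R,7S,8R,12R)-4,7-epoxy-3,8-dihydroxy-11-oxocembr-15(17)-en-16,12-olide | C=C1C(=O)O[C@]2(C)CC[C@@H]1C[C@H](O)[C@@]1(C)CC[C@H](O1)[C@](C)(O)CCC2=O | target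

**Step count and risks**

Total step count: 21. Longest linear sequence: 17 steps (steps 1–6 and 11–21 from cyclohex-2-en-1-one); steps 7–10 are the second branch.

The three steps most likely to fail:

Step 20, double epoxidation. The chiral dioxirane may meet a ring conformer that hides the required olefin face, giving poor facial selectivity at one or both olefins. The fallback hands control from the reagent to the substrate. Triene 29 is treated with achiral dimethyldioxirane in acetone at −20 °C, so that attack from the outside of the preferred ring conformer decides each face. If only one olefin then reacts from the wrong face, the catalyst is kept for that olefin alone and the ring bias is used for the other. No compound outside the list arises (F0), and the sequence returns to bis-epoxide 30.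

Step 17, ring closure. Oligomerisation, attack at the substituted π-allyl terminus C7, or E/Z scrambling through the π-allyl complex may erode the macrocyclisation. The fallback closes the same C9–C10 bond without palladium, by SN2 alkylation. Alcohol 22 is converted with MsCl, LiCl and 2,4,6-collidine in DMF at 0 °C into the allylic chloride tert-butyl 3-{(2R,5R)-5-[(2E,6E)-8-chloro-3,7-dimethylocta-2,6-dien-1-yl]-6-[(dimethylamino)methyl]-2-methyl-7-oxooxepan-2-yl}-3-oxopropanoate F1. This is added slowly to Cs2CO3 and catalytic NaI in MeCN at 50 °C (final 1 mM). The caesium enolate should alkylate the primary allylic carbon directly, a path that cannot reach C7 or isomerise the olefin, and the sequence returns to macrocycle 24.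

Step 21, cascade. Water may open the 3,4-epoxide first, or the C8 hydroxyl may close a six-membered ether, so that the cascade takes the wrong regiochemical course. The fallback stages the two C–O bond formations. Bis-epoxide 30 is treated with catalytic pyridinium p-toluenesulfonate in dry CH2Cl2 at 0 °C. Without water only the γ,δ-epoxy ketone can react, and the known epoxy ketone to bicyclic ketal isomerisation should give the 2,7-dioxabicyclo[2.2.1]heptane ketal of 30 (C11 bonded to the C7 and C8 oxygens, C8 inverted, 3,4-epoxide intact) F2, which is isolated. Aqueous acetic acid in THF then cleaves the strained ketal at its C11–O7 bond; the freed C7 hydroxyl closes the oxolane on C4 in the 5-exo mode, and hydration of the oxocarbenium ion gives the ketone and the C8 hydroxyl, returning to target 32.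

**Further compounds**

F1 | step 17 | tert-butyl 3-{(2R,5R)-5-[(2E,6E)-8-chloro-3,7-dimethylocta-2,6-dien-1-yl]-6-[(dimethylamino)methyl]-2-methyl-7-oxooxepan-2-yl}-3-oxopropanoate | O=C1O[C@](C(=O)CC(=O)OC(C)(C)C)(C)CC[C@@H](C1CN(C)C)C/C=C(C)/CC/C=C(C)/CCl
F0 | step 20 | none | none
F2 | step 21 | 2,7-dioxabicyclo[2.2.1]heptane ketal of 30 (C11 bonded to the C7 and C8 oxygens, C8 inverted, 3,4-epoxide intact) | C=C1C(=O)O[C@]2(C)CC[C@@H]1C[C@@H]3O[C@@]3(C)CC[C@@H]4O[C@@]25CC[C@@]4(C)O5
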